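**Retrosynthetic overview**
- The target is reached from the aryl silyl ether (R)-terpinen-4-yl 4-(tert-butyldimethylsilyloxy)-3,5-diprenylbenzoate by a single O-desilylation/O-methylation.
- The strategy rests on the benzene ring: O-bearing C4 lies para to the ester-bearing C1, and C3 and C5 carry the prenyl groups. C2 to C5 map onto a 1-dimethylamino-3-silyloxy-2,4-diprenylbuta-1,3-diene, and C1 and C6 onto a propiolate.
- The benzene ring is the only ring formed. A Diels-Alder reaction makes the C1-C2 and C5-C6 bonds and loss of dimethylamine aromatises the adduct. The cyclohexene ring and the stereocentre are bought with (R)-terpinen-4-ol.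
- The diene comes from 2,10-dimethylundeca-2,9-dien-6-one (aminomethylenation, then O-silylation of the dienolate). The ketone comes from dimethyl 3-oxoglutarate and two prenyl bromides.
- The dienophile comes from the lithium alkoxide of (R)-terpinen-4-ol and 3-(trimethylsilyl)propioloyl chloride, followed by C-desilylation.

Key step: step 8

Assumption: (R)-terpinen-4-ol is bought in high enantiomeric purity; because a direct carbodiimide esterification of this hindered tertiary alcohol with propiolic acid is unreliable, the propiolate is made through the lithium alkoxide and a C-silylated acid chloride.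

**Route**

Step 1
Reactants: 1 dimethyl 3-oxoglutarate; 2 prenyl bromide (2.1 equiv)
Product: 3 dimethyl 2,4-bis(3-methylbut-2-enyl)-3-oxopentanedioate (mixture of diastereomers)
Conditions: NaH (2.1 equiv, two portions), 2 (two portions), THF, 0 °C to rt
Reagents that add atoms: none
Why: Twofold C-alkylation of the β-keto diester enolate (acetoacetic ester type alkylation) with a reactive allylic bromide; after the first alkylation the unsubstituted C4 methylene is the more acidic and less hindered site, so the second prenyl group should enter at the other α-carbon.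

Step 2
Reactants: 3 dimethyl 2,4-bis(3-methylbut-2-enyl)-3-oxopentanedioate
Product: 5 2,10-dimethylundeca-2,9-dien-6-one, via 2,4-diprenyl-3-oxoglutaric acid 4 (not isolated)
Conditions: NaOH, H2O/MeOH, rt to 50 °C; then aq HCl to pH 3, 40 °C
Reagents that add atoms: none
Why: Saponification followed by decarboxylation of the β-keto diacid on mild acidification (ketonic hydrolysis of the acetoacetic ester synthesis) removes both ester carbons, and the trisubstituted alkenes tolerate dilute base and brief dilute acid.

Step 3
Reactants: 5 2,10-dimethylundeca-2,9-dien-6-one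
Product: 6 (5E)-5-[(dimethylamino)methylidene]-2,10-dimethylundeca-2,9-dien-6-one
Conditions: t-BuOCH(NMe2)2 (1.05 equiv), PhMe, 80 °C
Reagents that add atoms: tert-butoxybis(dimethylamino)methane, CN(C)C(OC(C)(C)C)N(C)C
Why: Aminomethylenation of an α-methylene ketone with an aminal ester gives the E vinylogous amide; the ketone is symmetrical so either methylene leads to 6, and the donor-substituted carbonyl of 6 is much less prone to a second condensation when about one equivalent of reagent is used.

Step 4
Reactants: 6 (5E)-5-[(dimethylamino)methylidene]-2,10-dimethylundeca-2,9-dien-6-one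
Product: 8 (1E,3Z)-1-dimethylamino-3-(tert-butyldimethylsilyloxy)-2,4-bis(3-methylbut-2-enyl)buta-1,3-diene, via potassium dienolate 7 (not isolated)
Conditions: KN(SiMe3)2, THF, −78 °C; t-BuMe2SiCl, −78 °C to rt; salts filtered off under argon, used crude
Reagents that add atoms: tert-butyldimethylsilyl chloride, CC(C)(C)[Si](C)(C)Cl
Why: Kinetic deprotonation of the vinylogous amide at the α'-methylene and O-silylation of the cross-conjugated dienolate is the standard preparation of 1-amino-3-silyloxydienes; the bulky branched vinyl group on the carbonyl should favour the Z enolate, which places the prenyl CH2 trans to C2.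

Step 5
Reactants: 9 3-(trimethylsilyl)propiolic acid
Product: 10 3-(trimethylsilyl)propioloyl chloride
Conditions: (COCl)2, DMF (cat.), CH2Cl2, 0 °C to rt; concentrated and used directly
Reagents that add atoms: oxalyl chloride, O=C(Cl)C(=O)Cl
Why: Acid chloride formation with oxalyl chloride under Vilsmeier catalysis; the C-silyl group masks the acidic alkyne C-H that would interfere with the alkoxide acylation in step 6.

Step 6
Reactants: 11 (R)-terpinen-4-ol; 10 3-(trimethylsilyl)propioloyl chloride
Product: 13 (R)-terpinen-4-yl 3-(trimethylsilyl)propiolate, via lithium (R)-terpinen-4-oxide 12 (not isolated)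
Conditions: n-BuLi, THF, −78 °C; then 10, −78 to 0 °C
Reagents that add atoms: none
Why: O-acylation of a preformed lithium tertiary alkoxide by an acid chloride is the reliable esterification for hindered tertiary alcohols, and it takes place at oxygen so the R carbinol centre is retained.

Step 7
Reactants: 13 (R)-terpinen-4-yl 3-(trimethylsilyl)propiolate
Product: 14 (R)-terpinen-4-yl propiolate
Conditions: Bu4NF, AcOH, THF, −20 °C
Reagents that add atoms: none
Why: Fluoride-induced protodesilylation of the alkynylsilane, which is especially labile next to the ester, with AcOH as buffer and proton source so that neither the ynoate nor the tertiary ester is attacked.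

Step 8
Reactants: 8 (1E,3Z)-1-dimethylamino-3-(tert-butyldimethylsilyloxy)-2,4-bis(3-methylbut-2-enyl)buta-1,3-diene; 14 (R)-terpinen-4-yl propiolate
Product: 16 (R)-terpinen-4-yl 4-(tert-butyldimethylsilyloxy)-3,5-bis(3-methylbut-2-enyl)benzoate, via cyclohexa-1,4-diene cycloadduct 15 (not isolated)
Conditions: PhMe, 60 °C, 14 (1.5 equiv); then SiO2, CH2Cl2, rt
Reagents that add atoms: none
Why: The electron-rich 1-amino-3-silyloxydiene adds to the electron-poor alkynoate in a concerted but strongly asynchronous normal-electron-demand Diels-Alder reaction, bonding first from diene C4 to the propiolate β-carbon and then from the amino-bearing C1 to the α-carbon, and cycloadduct 15 aromatises by 1,4-elimination of dimethylamine (C1-N and C4-H), which silica gel completes. The closest known reaction type is the cycloaddition of 1-dialkylamino-3-silyloxybuta-1,3-dienes with acetylenic esters, which gives para-silyloxy benzoates after loss of the amine. The benzene ring is closed intermolecularly as a (4+2) annulation, with four ring carbons from the diene and two from the alkyne. The two sp3 ring centres of 15 form as a mixture relative to the remote terpinenyl centre and are both destroyed on aromatisation, so no new stereocentre has to be controlled and the carbinol centre of 14 is not involved. The step needs regioselectivity, which is secured because C4 is the terminus made nucleophilic by both the nitrogen and the oxygen donor and the propiolate β-carbon is the electrophilic, unhindered position, so the ester carbon ends para to the silyloxy carbon; the 1E and 3Z geometries keep NMe2 and the prenyl CH2 on the outside of the s-cis diene. The excess of 14 allows for the part of it that the liberated dimethylamine captures by conjugate addition.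

Step 9
Reactants: 16 (R)-terpinen-4-yl 4-(tert-butyldimethylsilyloxy)-3,5-bis(3-methylbut-2-enyl)benzoate
Product: 18 (R)-terpinen-4-yl 4-methoxy-3,5-bis(3-methylbut-2-enyl)benzoate, via tetrabutylammonium phenoxide 17 (not isolated)
Conditions: Bu4NF, THF, 0 °C; then MeI, rt
Reagents that add atoms: iodomethane, CI
Why: Fluoride cleavage of the aryl silyl ether gives the phenoxide, which as its tetrabutylammonium salt is O-methylated by MeI in an SN2 reaction (one-pot desilylation and Williamson etherification); the hindered tertiary benzoate and the alkenes are inert.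

**Compound list**

1 | dimethyl 3-oxopentanedioate (dimethyl 3-oxoglutarate) | COC(=O)CC(=O)CC(=O)OC | starting material
2 | 1-bromo-3-methylbut-2-ene (prenyl bromide) | CC(C)=CCBr | starting material
3 | dimethyl 2,4-bis(3-methylbut-2-enyl)-3-oxopentanedioate (mixture of diastereomers, both centres lost in step 2) | COC(=O)C(CC=C(C)C)C(=O)C(CC=C(C)C)C(=O)OC | intermediate
4 | 2,4-bis(3-methylbut-2-enyl)-3-oxopentanedioic acid (not isolated) | OC(=O)C(CC=C(C)C)C(=O)C(CC=C(C)C)C(=O)O | intermediate
5 | 2,10-dimethylundeca-2,9-dien-6-one | CC(C)=CCCC(=O)CCC=C(C)C | intermediate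
6 | (5E)-5-[(dimethylamino)methylidene]-2,10-dimethylundeca-2,9-dien-6-one | CN(C)/C=C(CC=C(C)C)/C(=O)CCC=C(C)C | intermediate
7 | potassium (1E,3Z)-1-dimethylamino-2,4-bis(3-methylbut-2-enyl)buta-1,3-dien-3-olate (diene numbering of 8; not isolated) | CN(C)/C=C(CC=C(C)C)/C([O-])=C/CC=C(C)C.[K+] | intermediate
8 | (1E,3Z)-1-dimethylamino-3-(tert-butyldimethylsilyloxy)-2,4-bis(3-methylbut-2-enyl)buta-1,3-diene | CN(C)/C=C(CC=C(C)C)/C(O[Si](C)(C)C(C)(C)C)=C/CC=C(C)C | intermediate
9 | 3-(trimethylsilyl)prop-2-ynoic acid | C[Si](C)(C)C#CC(=O)O | starting material
10 | 3-(trimethylsilyl)prop-2-ynoyl chloride | C[Si](C)(C)C#CC(=O)Cl | intermediate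
11 | (R)-terpinen-4-ol, (1R)-4-methyl-1-(propan-2-yl)cyclohex-3-en-1-ol | O[C@@]1(C(C)C)CC=C(C)CC1 | starting material
12 | lithium (1R)-4-methyl-1-(propan-2-yl)cyclohex-3-en-1-olate (not isolated) | [Li+].[O-][C@@]1(C(C)C)CC=C(C)CC1 | intermediate
13 | (1R)-4-methyl-1-(propan-2-yl)cyclohex-3-en-1-yl 3-(trimethylsilyl)prop-2-ynoate | C[Si](C)(C)C#CC(=O)O[C@@]1(C(C)C)CC=C(C)CC1 | intermediate
14 | (1R)-4-methyl-1-(propan-2-yl)cyclohex-3-en-1-yl prop-2-ynoate, (R)-terpinen-4-yl propiolate | C#CC(=O)O[C@@]1(C(C)C)CC=C(C)CC1 | intermediate
15 | (R)-terpinen-4-yl 4-(tert-butyldimethylsilyloxy)-6-(dimethylamino)-3,5-bis(3-methylbut-2-enyl)cyclohexa-1,4-diene-1-carboxylate (NMe2 and the C3 prenyl group cis; mixture at the two ring centres relative to the terpinenyl centre, left unspecified because both are lost; not isolated) | CN(C)C1C(C(=O)O[C@@]2(C(C)C)CC=C(C)CC2)=CC(CC=C(C)C)C(O[Si](C)(C)C(C)(C)C)=C1CC=C(C)C | intermediate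
16 | (R)-terpinen-4-yl 4-(tert-butyldimethylsilyloxy)-3,5-bis(3-methylbut-2-enyl)benzoate | CC(C)(C)[Si](C)(C)Oc1c(CC=C(C)C)cc(C(=O)O[C@@]2(C(C)C)CC=C(C)CC2)cc1CC=C(C)C | intermediate
17 | tetrabutylammonium 2,6-bis(3-methylbut-2-enyl)-4-{[(1R)-4-methyl-1-(propan-2-yl)cyclohex-3-en-1-yl]oxycarbonyl}phenolate (not isolated) | CCCC[N+](CCCC)(CCCC)CCCC.[O-]c1c(CC=C(C)C)cc(C(=O)O[C@@]2(C(C)C)CC=C(C)CC2)cc1CC=C(C)C | intermediate
18 | (1R)-4-methyl-1-(propan-2-yl)cyclohex-3-en-1-yl 4-methoxy-3,5-bis(3-methylbut-2-enyl)benzoate | COc1c(CC=C(C)C)cc(C(=O)O[C@@]2(C(C)C)CC=C(C)CC2)cc1CC=C(C)C | target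

**Step count**
Total steps: 9. Longest linear sequence: 6 (steps 1, 2, 3, 4, 8, 9); the dienophile branch (steps 5, 6, 7) joins at step 8.

**Steps most likely to fail**

Step 8 (key step). What may go wrong: the cycloaddition of the tetrasubstituted diene may be slow, conjugate addition may stop short of ring closure, or the liberated dimethylamine may consume the propiolate before the diene does. The fallback is a cross-coupling approach that does not build the ring and sets out from (R)-terpinen-4-ol 11. Commercial 3,5-dibromo-4-methoxybenzoic acid is converted with (COCl)2 and catalytic DMF into 3,5-dibromo-4-methoxybenzoyl chloride F1. This acylates lithium alkoxide 12 (from 11 and n-BuLi, THF, −78 to 0 °C) to give (R)-terpinen-4-yl 3,5-dibromo-4-methoxybenzoate F2. A twofold Stille coupling of F2 with tributyl(3-methylbut-2-enyl)stannane, Pd(PPh3)4 (zerovalent palladium), DMF, 90 °C, should attach both prenyl groups through their CH2 termini and so comes back to the route at target 18.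

Step 1. What may go wrong: the second alkylation may take place at the already alkylated carbon, or over-alkylation and O-alkylation may occur, leaving ketones after step 2 that are hard to separate from 5. The fallback is a regiocontrolled hydrazone alkylation that sets out from prenyl bromide 2. Commercial 6-methylhept-5-en-2-one is condensed with 1,1-dimethylhydrazine to 6-methylhept-5-en-2-one N,N-dimethylhydrazone F3. Deprotonation of F3 at the methyl group with LiN(i-Pr)2 (THF, −78 to 0 °C) and alkylation with 2 gives 2,10-dimethylundeca-2,9-dien-6-one N,N-dimethylhydrazone F4. Two-phase hydrolysis of F4 with aqueous oxalic acid releases ketone 5, where the route is rejoined.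

Step 3. What may go wrong: condensation on both α-methylene groups, or incomplete conversion of the ketone. The fallback is a Claisen formylation followed by amine condensation and sets out from ketone 5. NaH and ethyl formate (cat. EtOH, Et2O, 0 °C to rt) give the sodium salt of the formyl ketone, which as an enolate resists a second formylation. Acidification gives (Z)-5-(hydroxymethylidene)-2,10-dimethylundeca-2,9-dien-6-one F5, and condensation of F5 with dimethylamine (THF solution, PhMe, MgSO4, rt) gives enaminone 6, where the route is rejoined.

**Further compounds**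

F1 | step 8 | 3,5-dibromo-4-methoxybenzoyl chloride | COc1c(Br)cc(C(=O)Cl)cc1Br
F2 | step 8 | (R)-terpinen-4-yl 3,5-dibromo-4-methoxybenzoate | COc1c(Br)cc(C(=O)O[C@@]2(C(C)C)CC=C(C)CC2)cc1Br
F3 | step 1 | 6-methylhept-5-en-2-one N,N-dimethylhydrazone (E) | C/C(=N\N(C)C)CCC=C(C)C
F4 | step 1 | 2,10-dimethylundeca-2,9-dien-6-one N,N-dimethylhydrazone | CN(C)N=C(CCC=C(C)C)CCC=C(C)C
F5 | step 3 | (Z)-5-(hydroxymethylidene)-2,10-dimethylundeca-2,9-dien-6-one | O/C=C(/CC=C(C)C)C(=O)CCC=C(C)C
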